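**Plan**
Ring numbering: C1 (CH bearing the acrylate), C2, C3, C4 (methyl carbinol), C5 (ketone), C6, C7, C8(Me)=C9, C10, C11, C12(Me)–C13 (oxirane), C14. Cuts, last-made bond first: C9–C10 (ring closure), C10=C11 and C12=C13 (two olefinations around a Sharpless epoxidation), C6–C7, C5–C6, C2–C3, and C1–side chain.
The C2–C3 cut is possible because C3–C4–C5 with the C4 methyl and hydroxyl is (S)-citramalic acid minus the carboxyl on C3, and C2–C1–C14–C13(O) is a 4-substituted δ-valerolactone (a 5-hydroxypentanoic acid) minus the carboxyl on C2. Both acids give unstabilised primary radicals with the stereocentres one carbon away.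
Forward: the lactone half (steps 1–5) and the citramalate half (6–7) are joined at C2–C3 (8); C13 is extended to the Z-allylic ether (9–12); C5 becomes a methyl ketone that is allylated with the C7–C9 iodoalkene (13–18); the side chain is oxidised to the acrylate (19–21); the oxirane is made (22–23) and given its vinyl group (24–25); the 14-membered ring closes last at C9–C10 (26).
Stereochemistry: C1 from a rhodium/(R)-BINAP conjugate addition, C4 from (S)-citramalic acid, E-C8=C9 from syn-carboalumination, Z-C12=C13 from a Wittig reaction with an α-silyloxy ketone, C12/C13 from Sharpless epoxidation with L-(+)-diethyl tartrate.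

Key step: step 8

Assumption: the rhodium/(R)-BINAP catalyst is taken to select the same enone face for the 1-substituted alkenyl group as it does for aryl groups, which corresponds to the (R)-lactone 5.
Abbreviations: PMB = 4-methoxybenzyl, TBS = tert-butyldimethylsilyl, TES = triethylsilyl, BBN = borabicyclo[3.3.1]nonane.

Step 1
Reactants: 1 2-bromoprop-2-en-1-ol
Product: 2 1-{[(2-bromoprop-2-en-1-yl)oxy]methyl}-4-methoxybenzene
Conditions: NaH, 4-methoxybenzyl chloride, n-Bu4NI (cat.), THF/DMF, 0 °C → rt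
Reagents that add atoms: 4-methoxybenzyl chloride COc1ccc(CCl)cc1
Why: Williamson etherification of the primary allylic alkoxide gives a PMB ether that tolerates every step up to its oxidative removal in step 19.

Step 2
Reactants: 2 1-{[(2-bromoprop-2-en-1-yl)oxy]methyl}-4-methoxybenzene
Product: 3 2-[3-(PMB-oxy)prop-1-en-2-yl]-4,4,5,5-tetramethyl-1,3,2-dioxaborolane
Conditions: bis(pinacolato)diboron, PdCl2(PPh3)2 (3 mol%), PPh3, KOPh, toluene, 50 °C
Reagents that add atoms: bis(pinacolato)diboron CC1(C)OB(OC1(C)C)B1OC(C)(C)C(C)(C)O1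
Why: Miyaura borylation of the alkenyl bromide under phenoxide activation exchanges bromine for boron without touching the allylic ether.

Step 3
Reactants: 3 2-[3-(PMB-oxy)prop-1-en-2-yl]-4,4,5,5-tetramethyl-1,3,2-dioxaborolane; 4 5,6-dihydro-2H-pyran-2-one
Product: 5 (R)-4-[3-(PMB-oxy)prop-1-en-2-yl]tetrahydro-2H-pyran-2-one
Conditions: [Rh(cod)Cl]2 (2.5 mol%), (R)-BINAP (6 mol%), KOH (20 mol%), 1,4-dioxane/H2O 10:1, 50 °C; mildly acidic work-up
Reagents that add atoms: none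
Why: Hayashi–Miyaura reaction, in which the alkenyl–rhodium species adds 1,4 to the unsaturated lactone and the enolate is protonated by water; the C1 stereocentre is set by the face selection of the (R)-BINAP ligand.

Step 4
Reactants: 5 (R)-4-[3-(PMB-oxy)prop-1-en-2-yl]tetrahydro-2H-pyran-2-one
Product: 8 (R)-5-(TBS-oxy)-3-[3-(PMB-oxy)prop-1-en-2-yl]pentanoic acid, via lithium hydroxy carboxylate 6 (not isolated), via bis-silyl ester 7 (not isolated)
Conditions: LiOH·H2O, THF/H2O, rt; evaporate; TBSCl, imidazole, DMF, rt; then K2CO3, MeOH/THF/H2O, rt; work-up at pH 5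
Reagents that add atoms: lithium hydroxide [Li+].[OH-]; tert-butyldimethylsilyl chloride CC(C)(C)[Si](C)(C)Cl
Why: Saponification opens the lactone, silylation caps the C13 hydroxyl before it can relactonise, and the labile silyl ester is cleaved selectively by carbonate to free the C2 acid.

Step 5
Reactants: 8 (R)-5-(TBS-oxy)-3-[3-(PMB-oxy)prop-1-en-2-yl]pentanoic acid; 9 N-hydroxyphthalimide
Product: 10 1,3-dioxoisoindolin-2-yl (R)-5-(TBS-oxy)-3-[3-(PMB-oxy)prop-1-en-2-yl]pentanoate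
Conditions: N,N'-diisopropylcarbodiimide, DMAP (10 mol%), CH2Cl2, rt
Reagents that add atoms: none
Why: Steglich-type carbodiimide esterification gives the redox-active ester under neutral conditions that leave both ethers intact.

Step 6
Reactants: 11 (S)-citramalic acid
Product: 12 2-[(4S)-2,2,4-trimethyl-5-oxo-1,3-dioxolan-4-yl]acetic acid
Conditions: 2,2-dimethoxypropane, TsOH·H2O (5 mol%), rt
Reagents that add atoms: 2,2-dimethoxypropane COC(C)(C)OC
Why: Acid-catalysed acetonide exchange ties the α-hydroxy acid into the five-membered dioxolanone and leaves the β-carboxyl free; C4 is not touched.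

Step 7
Reactants: 12 2-[(4S)-2,2,4-trimethyl-5-oxo-1,3-dioxolan-4-yl]acetic acid; 9 N-hydroxyphthalimide
Product: 13 1,3-dioxoisoindolin-2-yl 2-[(4S)-2,2,4-trimethyl-5-oxo-1,3-dioxolan-4-yl]acetate
Conditions: N,N'-diisopropylcarbodiimide, DMAP (10 mol%), CH2Cl2, rt
Reagents that add atoms: none
Why: The same carbodiimide esterification converts the free carboxyl into the second redox-active ester.

Step 8
Reactants: 10 1,3-dioxoisoindolin-2-yl (R)-5-(TBS-oxy)-3-[3-(PMB-oxy)prop-1-en-2-yl]pentanoate; 13 1,3-dioxoisoindolin-2-yl 2-[(4S)-2,2,4-trimethyl-5-oxo-1,3-dioxolan-4-yl]acetate (3 equiv)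
Product: 14 (5S)-5-{(3S)-5-(TBS-oxy)-3-[3-(PMB-oxy)prop-1-en-2-yl]pentyl}-2,2,5-trimethyl-1,3-dioxolan-4-one
Conditions: NiCl2·6H2O (20 mol%), 2,2'-bipyridine (40 mol%), AgNO3 (30 mol%), NMP, Mg anode, reticulated vitreous carbon cathode, constant current, rt
Reagents that add atoms: none
Why: Cathodically generated low-valent nickel–bipyridine species pass single electrons to both N-acyloxyphthalimides, each of which loses phthalimide anion and CO2 to give a primary radical (C2 from 10, C3 from 13); nickel captures the two radicals in turn and reductive elimination from the dialkylnickel forms the C2–C3 bond. The closest known reaction is the nickel-electrocatalytic doubly decarboxylative sp3–sp3 coupling of two redox-active esters with one partner in excess. No ring closes and no stereocentre is created; C1 and C4 each sit one carbon away from a radical site and pass through unchanged. The selectivity needed is cross- over homo-coupling, and it is secured by the threefold excess of the two-step ester 13, so that 10 is consumed mainly in the hetero-coupling and the symmetrical dimer of 13 is separated. The C2 radical is a 3-butenyl radical whose 1,2-vinyl shift through a cyclopropylcarbinyl radical should be much slower than capture by nickel, and the C3 radical carries only a β-ketal oxygen that does not fragment, so both should couple with their skeletons intact.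

Step 9
Reactants: 14 (5S)-5-{(3S)-5-(TBS-oxy)-3-[3-(PMB-oxy)prop-1-en-2-yl]pentyl}-2,2,5-trimethyl-1,3-dioxolan-4-one
Product: 15 (5S)-5-{(3S)-5-hydroxy-3-[3-(PMB-oxy)prop-1-en-2-yl]pentyl}-2,2,5-trimethyl-1,3-dioxolan-4-one
Conditions: HF·pyridine, pyridine, THF, 0 °C → rt
Reagents that add atoms: none
Why: Buffered fluoride desilylation removes the only silyl group and should leave the dioxolanone and the PMB ether untouched.

Step 10
Reactants: 15 (5S)-5-{(3S)-5-hydroxy-3-[3-(PMB-oxy)prop-1-en-2-yl]pentyl}-2,2,5-trimethyl-1,3-dioxolan-4-one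
Product: 16 (5S)-5-{(3S)-5-iodo-3-[3-(PMB-oxy)prop-1-en-2-yl]pentyl}-2,2,5-trimethyl-1,3-dioxolan-4-one
Conditions: I2, PPh3, imidazole, CH2Cl2, 0 °C
Reagents that add atoms: iodine II
Why: Appel-type iodination converts the primary C13 alcohol into the iodide under neutral conditions.

Step 11
Reactants: 16 (5S)-5-{(3S)-5-iodo-3-[3-(PMB-oxy)prop-1-en-2-yl]pentyl}-2,2,5-trimethyl-1,3-dioxolan-4-one
Product: 17 {(3S)-3-[3-(PMB-oxy)prop-1-en-2-yl]-5-[(4S)-2,2,4-trimethyl-5-oxo-1,3-dioxolan-4-yl]pentyl}triphenylphosphonium iodide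
Conditions: PPh3 (3 equiv), MeCN, 80 °C
Reagents that add atoms: triphenylphosphine c1ccccc1P(c1ccccc1)c1ccccc1
Why: SN2 quaternisation of triphenylphosphine by the unhindered primary iodide gives the phosphonium salt.

Step 12
Reactants: 17 {(3S)-3-[3-(PMB-oxy)prop-1-en-2-yl]-5-[(4S)-2,2,4-trimethyl-5-oxo-1,3-dioxolan-4-yl]pentyl}triphenylphosphonium iodide; 18 1-(TBS-oxy)propan-2-one
Product: 20 (5S)-5-{(3S,5Z)-7-(TBS-oxy)-6-methyl-3-[3-(PMB-oxy)prop-1-en-2-yl]hept-5-en-1-yl}-2,2,5-trimethyl-1,3-dioxolan-4-one, via phosphonium ylide 19 (not isolated)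
Conditions: NaN(SiMe3)2, THF, −78 °C; then 18 (2 equiv), −78 °C → rt
Reagents that add atoms: none
Why: Wittig olefination of a non-stabilised ylide with an α-silyloxy methyl ketone places the oxygenated carbon (C11) cis to the ylide chain (C14), giving the Z-trisubstituted alkene; the lactone-type carbonyl on the fully substituted C4 is much less reactive than the ketone at −78 °C.

Step 13
Reactants: 20 (5S)-5-{(3S,5Z)-7-(TBS-oxy)-6-methyl-3-[3-(PMB-oxy)prop-1-en-2-yl]hept-5-en-1-yl}-2,2,5-trimethyl-1,3-dioxolan-4-one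
Product: 21 (2S,5S,7Z)-9-(TBS-oxy)-2-hydroxy-N-methoxy-N,2,8-trimethyl-5-[3-(PMB-oxy)prop-1-en-2-yl]non-7-enamide
Conditions: MeNH(OMe)·HCl, i-PrMgCl, THF, −20 → 0 °C
Reagents that add atoms: N,O-dimethylhydroxylamine hydrochloride CNOC.Cl
Why: Aminolysis of the activated dioxolanone carbonyl by the magnesium amide gives the Weinreb amide, with loss of acetone uncovering the C4 hydroxyl.

Step 14
Reactants: 21 (2S,5S,7Z)-9-(TBS-oxy)-2-hydroxy-N-methoxy-N,2,8-trimethyl-5-[3-(PMB-oxy)prop-1-en-2-yl]non-7-enamide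
Product: 22 (2S,5S,7Z)-9-(TBS-oxy)-N-methoxy-N,2,8-trimethyl-5-[3-(PMB-oxy)prop-1-en-2-yl]-2-(TES-oxy)non-7-enamide
Conditions: TESOTf, 2,6-lutidine, CH2Cl2, −78 → 0 °C
Reagents that add atoms: triethylsilyl trifluoromethanesulfonate CC[Si](CC)(CC)OS(=O)(=O)C(F)(F)F
Why: Silyl triflate silylation of the tertiary alcohol removes the acidic proton before the two carbanion steps that follow.

Step 15
Reactants: 22 (2S,5S,7Z)-9-(TBS-oxy)-N-methoxy-N,2,8-trimethyl-5-[3-(PMB-oxy)prop-1-en-2-yl]-2-(TES-oxy)non-7-enamide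
Product: 23 (3S,6S,8Z)-10-(TBS-oxy)-3,9-dimethyl-6-[3-(PMB-oxy)prop-1-en-2-yl]-3-(TES-oxy)dec-8-en-2-one
Conditions: MeMgBr, THF, 0 °C
Reagents that add atoms: methylmagnesium bromide C[Mg]Br
Why: Weinreb ketone synthesis, in which the chelated tetrahedral intermediate stops the addition at the methyl ketone (C5 with C6 as its methyl).

Step 16
Reactants: 24 prop-2-yn-1-ol
Product: 26 (E)-3-iodo-2-methylprop-2-en-1-ol, via alkenylalane 25 (not isolated)
Conditions: AlMe3 (3 equiv), Cp2ZrCl2 (25 mol%), CH2Cl2, 0 °C → rt; then I2, THF, −30 → 0 °C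
Reagents that add atoms: trimethylaluminium C[Al](C)C; iodine II
Why: Negishi zirconium-catalysed carboalumination adds methyl and aluminium syn across the alkyne and iodinolysis proceeds with retention, fixing iodine cis to methyl (the future E-C8=C9).

Step 17
Reactants: 26 (E)-3-iodo-2-methylprop-2-en-1-ol
Product: 27 (E)-3-bromo-1-iodo-2-methylprop-1-ene
Conditions: CBr4, PPh3, CH2Cl2, 0 °C
Reagents that add atoms: carbon tetrabromide BrC(Br)(Br)Br
Why: Appel bromination converts the allylic alcohol into the allylic bromide without changing the alkene geometry.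

Step 18
Reactants: 23 (3S,6S,8Z)-10-(TBS-oxy)-3,9-dimethyl-6-[3-(PMB-oxy)prop-1-en-2-yl]-3-(TES-oxy)dec-8-en-2-one; 27 (E)-3-bromo-1-iodo-2-methylprop-1-ene
Product: 29 (1E,6S,9S,11Z)-13-(TBS-oxy)-1-iodo-2,6,12-trimethyl-9-[3-(PMB-oxy)prop-1-en-2-yl]-6-(TES-oxy)trideca-1,11-dien-5-one, via lithium enolate 28 (not isolated)
Conditions: LiN(i-Pr)2, THF, −78 °C; then 27 (1.5 equiv), DMPU, −78 → −30 °C
Reagents that add atoms: none
Why: Kinetic enolate alkylation: C6 is the only enolisable position because C4 is fully substituted, the α-silyloxy methyl ketone enolate is a well-behaved nucleophile, and the allylic bromide reacts by SN2 while the vinyl iodide is inert to the amide base.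

Step 19
Reactants: 29 (1E,6S,9S,11Z)-13-(TBS-oxy)-1-iodo-2,6,12-trimethyl-9-[3-(PMB-oxy)prop-1-en-2-yl]-6-(TES-oxy)trideca-1,11-dien-5-one
Product: 30 (1E,6S,9S,11Z)-13-(TBS-oxy)-9-(3-hydroxyprop-1-en-2-yl)-1-iodo-2,6,12-trimethyl-6-(TES-oxy)trideca-1,11-dien-5-one
Conditions: DDQ, CH2Cl2/pH 7 phosphate buffer, 0 °C
Reagents that add atoms: none
Why: Oxidative cleavage of the PMB ether by DDQ frees only the side-chain allylic alcohol and leaves both silyl ethers and the iodoalkene in place.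

Step 20
Reactants: 30 (1E,6S,9S,11Z)-13-(TBS-oxy)-9-(3-hydroxyprop-1-en-2-yl)-1-iodo-2,6,12-trimethyl-6-(TES-oxy)trideca-1,11-dien-5-one
Product: 31 2-[(2Z,5S,8S,12E)-1-(TBS-oxy)-13-iodo-2,8,12-trimethyl-9-oxo-8-(TES-oxy)trideca-2,12-dien-5-yl]prop-2-enal
Conditions: Dess–Martin periodinane, NaHCO3, CH2Cl2, 0 °C → rt
Reagents that add atoms: none
Why: Dess–Martin oxidation takes the primary allylic alcohol to the 2-substituted acrolein under buffered conditions.

Step 21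
Reactants: 31 2-[(2Z,5S,8S,12E)-1-(TBS-oxy)-13-iodo-2,8,12-trimethyl-9-oxo-8-(TES-oxy)trideca-2,12-dien-5-yl]prop-2-enal
Product: 33 methyl 2-[(2Z,5S,8S,12E)-1-(TBS-oxy)-13-iodo-2,8,12-trimethyl-9-oxo-8-(TES-oxy)trideca-2,12-dien-5-yl]prop-2-enoate, via acrylic acid 32 (not isolated)
Conditions: NaClO2, NaH2PO4, 2-methylbut-2-ene, t-BuOH/H2O, 0 °C; then TMSCHN2, toluene/MeOH, 0 °C
Reagents that add atoms: sodium chlorite [Na+].[O-]Cl=O; (trimethylsilyl)diazomethane C[Si](C)(C)C=[N+]=[N-]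
Why: Pinnick oxidation converts the enal into the acrylic acid with the alkene scavenger protecting the other double bonds, and diazoalkane methylation gives the methyl acrylate, which from here on is the form in which the side-chain alkene is inert to boranes.

Step 22
Reactants: 33 methyl 2-[(2Z,5S,8S,12E)-1-(TBS-oxy)-13-iodo-2,8,12-trimethyl-9-oxo-8-(TES-oxy)trideca-2,12-dien-5-yl]prop-2-enoate
Product: 34 methyl 2-[(2Z,5S,8S,12E)-1,8-dihydroxy-13-iodo-2,8,12-trimethyl-9-oxotrideca-2,12-dien-5-yl]prop-2-enoate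
Conditions: HF (48% aq.), MeCN, 0 °C → rt
Reagents that add atoms: none
Why: Acidic fluoride desilylation removes the primary allylic TBS ether and then the tertiary TES ether, at a point where no acid-sensitive group is present.

Step 23
Reactants: 34 methyl 2-[(2Z,5S,8S,12E)-1,8-dihydroxy-13-iodo-2,8,12-trimethyl-9-oxotrideca-2,12-dien-5-yl]prop-2-enoate
Product: 35 methyl 2-{(2S,5S,9E)-5-hydroxy-1-[(2R,3S)-3-(hydroxymethyl)-3-methyloxiran-2-yl]-10-iodo-5,9-dimethyl-6-oxodec-9-en-2-yl}prop-2-enoate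
Conditions: Ti(Oi-Pr)4, L-(+)-diethyl tartrate, t-BuOOH, 4 Å molecular sieves, CH2Cl2, −20 °C
Reagents that add atoms: tert-butyl hydroperoxide CC(C)(C)OO
Why: Sharpless asymmetric epoxidation acts only on the allylic alcohol; with L-(+)-tartrate a (Z)-allylic alcohol gives the (2S,3R)-2,3-epoxy alcohol, which is the 12S,13R cis-oxirane of the target, by reagent control.

Step 24
Reactants: 35 methyl 2-{(2S,5S,9E)-5-hydroxy-1-[(2R,3S)-3-(hydroxymethyl)-3-methyloxiran-2-yl]-10-iodo-5,9-dimethyl-6-oxodec-9-en-2-yl}prop-2-enoate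
Product: 36 methyl 2-{(2S,5S,9E)-1-[(2R,3R)-3-formyl-3-methyloxiran-2-yl]-5-hydroxy-10-iodo-5,9-dimethyl-6-oxodec-9-en-2-yl}prop-2-enoate
Conditions: Dess–Martin periodinane, NaHCO3, CH2Cl2, 0 °C
Reagents that add atoms: none
Why: Buffered Dess–Martin oxidation gives the epoxy aldehyde, which has no α-hydrogen and cannot epimerise; the tertiary alcohol is not oxidised.

Step 25
Reactants: 36 methyl 2-{(2S,5S,9E)-1-[(2R,3R)-3-formyl-3-methyloxiran-2-yl]-5-hydroxy-10-iodo-5,9-dimethyl-6-oxodec-9-en-2-yl}prop-2-enoate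
Product: 37 methyl 2-{(2S,5S,9E)-1-[(2R,3S)-3-ethenyl-3-methyloxiran-2-yl]-5-hydroxy-10-iodo-5,9-dimethyl-6-oxodec-9-en-2-yl}prop-2-enoate
Conditions: Ph3PCH3Br, KN(SiMe3)2, THF, 0 °C; then 36, −78 → 0 °C (1.2 equiv ylide)
Reagents that add atoms: methyltriphenylphosphonium bromide [Br-].C[P+](c1ccccc1)(c1ccccc1)c1ccccc1
Why: Wittig methylenation; at −78 °C the ylide should take the very electrophilic epoxy aldehyde ahead of the hindered C5 ketone and the 2-substituted acrylate, and it is too weak a base to deprotonate the tertiary alcohol.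

Step 26
Reactants: 37 methyl 2-{(2S,5S,9E)-1-[(2R,3S)-3-ethenyl-3-methyloxiran-2-yl]-5-hydroxy-10-iodo-5,9-dimethyl-6-oxodec-9-en-2-yl}prop-2-enoate
Product: 39 methyl 2-[(1S,4S,8E,12S,13R)-12,13-epoxy-4-hydroxy-4,8,12-trimethyl-5-oxocyclotetradec-8-en-1-yl]prop-2-enoate (CNP0154954.4; ring numbered as in the plan), via alkylborane 38 (not isolated)
Conditions: 9-BBN dimer, THF, 0 °C → rt; then slow addition to PdCl2(dppf) (20 mol%), AsPh3, Cs2CO3, DMF/THF/H2O, rt, about 1 mM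
Reagents that add atoms: none
Why: Anti-Markovnikov hydroboration of the only unconjugated monosubstituted alkene puts boron on C10 (the conjugated acrylate, the iodoalkene and the hindered ketone should react more slowly), and intramolecular B-alkyl Suzuki–Miyaura coupling with the C9 iodide on zerovalent palladium closes the 14-membered ring at C9–C10 with retention of the E geometry, high dilution favouring ring closure over oligomers.

**Compound list**
1 | 2-bromoprop-2-en-1-ol | C=C(Br)CO | starting material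
2 | 1-{[(2-bromoprop-2-en-1-yl)oxy]methyl}-4-methoxybenzene | C=C(Br)COCc1ccc(OC)cc1 | intermediate
3 | 2-[3-(PMB-oxy)prop-1-en-2-yl]-4,4,5,5-tetramethyl-1,3,2-dioxaborolane | C=C(COCc1ccc(OC)cc1)B1OC(C)(C)C(C)(C)O1 | intermediate
4 | 5,6-dihydro-2H-pyran-2-one | O=C1C=CCCO1 | starting material
5 | (R)-4-[3-(PMB-oxy)prop-1-en-2-yl]tetrahydro-2H-pyran-2-one | O=C1C[C@H](C(=C)COCc2ccc(OC)cc2)CCO1 | intermediate
6 | lithium (R)-5-hydroxy-3-[3-(PMB-oxy)prop-1-en-2-yl]pentanoate | [Li+].[O-]C(=O)C[C@H](C(=C)COCc1ccc(OC)cc1)CCO | intermediate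
7 | tert-butyldimethylsilyl (R)-5-(TBS-oxy)-3-[3-(PMB-oxy)prop-1-en-2-yl]pentanoate | CC(C)(C)[Si](C)(C)OC(=O)C[C@H](C(=C)COCc1ccc(OC)cc1)CCO[Si](C)(C)C(C)(C)C | intermediate
8 | (R)-5-(TBS-oxy)-3-[3-(PMB-oxy)prop-1-en-2-yl]pentanoic acid | OC(=O)C[C@H](C(=C)COCc1ccc(OC)cc1)CCO[Si](C)(C)C(C)(C)C | intermediate
9 | N-hydroxyphthalimide | ON1C(=O)c2ccccc2C1=O | starting material
10 | 1,3-dioxoisoindolin-2-yl (R)-5-(TBS-oxy)-3-[3-(PMB-oxy)prop-1-en-2-yl]pentanoate | O=C(ON1C(=O)c2ccccc2C1=O)C[C@H](C(=C)COCc1ccc(OC)cc1)CCO[Si](C)(C)C(C)(C)C | intermediate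
11 | (S)-citramalic acid | C[C@](O)(CC(=O)O)C(=O)O | starting material
12 | 2-[(4S)-2,2,4-trimethyl-5-oxo-1,3-dioxolan-4-yl]acetic acid | OC(=O)C[C@]1(C)OC(C)(C)OC1=O | intermediate
13 | 1,3-dioxoisoindolin-2-yl 2-[(4S)-2,2,4-trimethyl-5-oxo-1,3-dioxolan-4-yl]acetate | O=C(ON1C(=O)c2ccccc2C1=O)C[C@]1(C)OC(C)(C)OC1=O | intermediate
14 | (5S)-5-{(3S)-5-(TBS-oxy)-3-[3-(PMB-oxy)prop-1-en-2-yl]pentyl}-2,2,5-trimethyl-1,3-dioxolan-4-one | CC(C)(C)[Si](C)(C)OCC[C@@H](C(=C)COCc1ccc(OC)cc1)CC[C@]1(C)OC(C)(C)OC1=O | intermediate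
15 | (5S)-5-{(3S)-5-hydroxy-3-[3-(PMB-oxy)prop-1-en-2-yl]pentyl}-2,2,5-trimethyl-1,3-dioxolan-4-one | OCC[C@@H](C(=C)COCc1ccc(OC)cc1)CC[C@]1(C)OC(C)(C)OC1=O | intermediate
16 | (5S)-5-{(3S)-5-iodo-3-[3-(PMB-oxy)prop-1-en-2-yl]pentyl}-2,2,5-trimethyl-1,3-dioxolan-4-one | ICC[C@@H](C(=C)COCc1ccc(OC)cc1)CC[C@]1(C)OC(C)(C)OC1=O | intermediate
17 | {(3S)-3-[3-(PMB-oxy)prop-1-en-2-yl]-5-[(4S)-2,2,4-trimethyl-5-oxo-1,3-dioxolan-4-yl]pentyl}triphenylphosphonium iodide | [I-].c1ccccc1[P+](c1ccccc1)(c1ccccc1)CC[C@@H](C(=C)COCc1ccc(OC)cc1)CC[C@]1(C)OC(C)(C)OC1=O | intermediate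
18 | 1-(TBS-oxy)propan-2-one | CC(=O)CO[Si](C)(C)C(C)(C)C | starting material
19 | {(3S)-3-[3-(PMB-oxy)prop-1-en-2-yl]-5-[(4S)-2,2,4-trimethyl-5-oxo-1,3-dioxolan-4-yl]pentylidene}triphenylphosphorane | c1ccccc1P(c1ccccc1)(c1ccccc1)=CC[C@@H](C(=C)COCc1ccc(OC)cc1)CC[C@]1(C)OC(C)(C)OC1=O | intermediate
20 | (5S)-5-{(3S,5Z)-7-(TBS-oxy)-6-methyl-3-[3-(PMB-oxy)prop-1-en-2-yl]hept-5-en-1-yl}-2,2,5-trimethyl-1,3-dioxolan-4-one | CC(C)(C)[Si](C)(C)OC/C(C)=C\C[C@@H](C(=C)COCc1ccc(OC)cc1)CC[C@]1(C)OC(C)(C)OC1=O | intermediate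
21 | (2S,5S,7Z)-9-(TBS-oxy)-2-hydroxy-N-methoxy-N,2,8-trimethyl-5-[3-(PMB-oxy)prop-1-en-2-yl]non-7-enamide | CC(C)(C)[Si](C)(C)OC/C(C)=C\C[C@@H](C(=C)COCc1ccc(OC)cc1)CC[C@](C)(O)C(=O)N(C)OC | intermediate
22 | (2S,5S,7Z)-9-(TBS-oxy)-N-methoxy-N,2,8-trimethyl-5-[3-(PMB-oxy)prop-1-en-2-yl]-2-(TES-oxy)non-7-enamide | CC(C)(C)[Si](C)(C)OC/C(C)=C\C[C@@H](C(=C)COCc1ccc(OC)cc1)CC[C@](C)(O[Si](CC)(CC)CC)C(=O)N(C)OC | intermediate
23 | (3S,6S,8Z)-10-(TBS-oxy)-3,9-dimethyl-6-[3-(PMB-oxy)prop-1-en-2-yl]-3-(TES-oxy)dec-8-en-2-one | CC(C)(C)[Si](C)(C)OC/C(C)=C\C[C@@H](C(=C)COCc1ccc(OC)cc1)CC[C@](C)(O[Si](CC)(CC)CC)C(C)=O | intermediate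
24 | prop-2-yn-1-ol | C#CCO | starting material
25 | (E)-[3-(dimethylalumanyloxy)-2-methylprop-1-en-1-yl]dimethylalumane | C[Al](C)/C=C(\C)CO[Al](C)C | intermediate
26 | (E)-3-iodo-2-methylprop-2-en-1-ol | OC/C(C)=C/I | intermediate
27 | (E)-3-bromo-1-iodo-2-methylprop-1-ene | BrC/C(C)=C/I | intermediate
28 | lithium enolate of 23 (lithium (3S,6S,8Z)-10-(TBS-oxy)-3,9-dimethyl-6-[3-(PMB-oxy)prop-1-en-2-yl]-3-(TES-oxy)deca-1,8-dien-2-olate) | CC(C)(C)[Si](C)(C)OC/C(C)=C\C[C@@H](C(=C)COCc1ccc(OC)cc1)CC[C@](C)(O[Si](CC)(CC)CC)C(=C)[O-].[Li+] | intermediate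
29 | (1E,6S,9S,11Z)-13-(TBS-oxy)-1-iodo-2,6,12-trimethyl-9-[3-(PMB-oxy)prop-1-en-2-yl]-6-(TES-oxy)trideca-1,11-dien-5-one | CC(C)(C)[Si](C)(C)OC/C(C)=C\C[C@@H](C(=C)COCc1ccc(OC)cc1)CC[C@](C)(O[Si](CC)(CC)CC)C(=O)CC/C(C)=C/I | intermediate
30 | (1E,6S,9S,11Z)-13-(TBS-oxy)-9-(3-hydroxyprop-1-en-2-yl)-1-iodo-2,6,12-trimethyl-6-(TES-oxy)trideca-1,11-dien-5-one | CC(C)(C)[Si](C)(C)OC/C(C)=C\C[C@@H](C(=C)CO)CC[C@](C)(O[Si](CC)(CC)CC)C(=O)CC/C(C)=C/I | intermediate
31 | 2-[(2Z,5S,8S,12E)-1-(TBS-oxy)-13-iodo-2,8,12-trimethyl-9-oxo-8-(TES-oxy)trideca-2,12-dien-5-yl]prop-2-enal | CC(C)(C)[Si](C)(C)OC/C(C)=C\C[C@@H](C(=C)C=O)CC[C@](C)(O[Si](CC)(CC)CC)C(=O)CC/C(C)=C/I | intermediate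
32 | 2-[(2Z,5S,8S,12E)-1-(TBS-oxy)-13-iodo-2,8,12-trimethyl-9-oxo-8-(TES-oxy)trideca-2,12-dien-5-yl]prop-2-enoic acid | CC(C)(C)[Si](C)(C)OC/C(C)=C\C[C@@H](C(=C)C(=O)O)CC[C@](C)(O[Si](CC)(CC)CC)C(=O)CC/C(C)=C/I | intermediate
33 | methyl 2-[(2Z,5S,8S,12E)-1-(TBS-oxy)-13-iodo-2,8,12-trimethyl-9-oxo-8-(TES-oxy)trideca-2,12-dien-5-yl]prop-2-enoate | CC(C)(C)[Si](C)(C)OC/C(C)=C\C[C@@H](C(=C)C(=O)OC)CC[C@](C)(O[Si](CC)(CC)CC)C(=O)CC/C(C)=C/I | intermediate
34 | methyl 2-[(2Z,5S,8S,12E)-1,8-dihydroxy-13-iodo-2,8,12-trimethyl-9-oxotrideca-2,12-dien-5-yl]prop-2-enoate | OC/C(C)=C\C[C@@H](C(=C)C(=O)OC)CC[C@](C)(O)C(=O)CC/C(C)=C/I | intermediate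
35 | methyl 2-{(2S,5S,9E)-5-hydroxy-1-[(2R,3S)-3-(hydroxymethyl)-3-methyloxiran-2-yl]-10-iodo-5,9-dimethyl-6-oxodec-9-en-2-yl}prop-2-enoate | OC[C@]1(C)O[C@@H]1C[C@@H](C(=C)C(=O)OC)CC[C@](C)(O)C(=O)CC/C(C)=C/I | intermediate
36 | methyl 2-{(2S,5S,9E)-1-[(2R,3R)-3-formyl-3-methyloxiran-2-yl]-5-hydroxy-10-iodo-5,9-dimethyl-6-oxodec-9-en-2-yl}prop-2-enoate | O=C[C@]1(C)O[C@@H]1C[C@@H](C(=C)C(=O)OC)CC[C@](C)(O)C(=O)CC/C(C)=C/I | intermediate
37 | methyl 2-{(2S,5S,9E)-1-[(2R,3S)-3-ethenyl-3-methyloxiran-2-yl]-5-hydroxy-10-iodo-5,9-dimethyl-6-oxodec-9-en-2-yl}prop-2-enoate | C=C[C@]1(C)O[C@@H]1C[C@@H](C(=C)C(=O)OC)CC[C@](C)(O)C(=O)CC/C(C)=C/I | intermediate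
38 | methyl 2-[(2S,5S,9E)-1-{(2R,3S)-3-[2-(9-BBN-9-yl)ethyl]-3-methyloxiran-2-yl}-5-hydroxy-10-iodo-5,9-dimethyl-6-oxodec-9-en-2-yl]prop-2-enoate | B1(CC[C@]2(C)O[C@@H]2C[C@@H](C(=C)C(=O)OC)CC[C@](C)(O)C(=O)CC/C(C)=C/I)C2CCCC1CCC2 | intermediate
39 | methyl 2-[(1S,4S,8E,12S,13R)-12,13-epoxy-4-hydroxy-4,8,12-trimethyl-5-oxocyclotetradec-8-en-1-yl]prop-2-enoate (CNP0154954.4) | C=C(C(=O)OC)[C@H]1CC[C@](C)(O)C(=O)CC/C(C)=C/CC[C@]2(C)O[C@@H]2C1 | target

**Step count**
Total: 26 steps. Longest linear sequence: 22 steps (1–5, 8–15, 18–26).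

**Steps most likely to fail**

Step 26 (hydroboration and ring closure). The borane may bind the oxirane oxygen and deliver hydride to C10 in an SN2′ sense, opening the vinyl oxirane, or reduce the C5 ketone, before it adds across C10=C11; slow transmetalation at high dilution would add protodeboronation. The fallback closes the ring before the epoxide exists. It sets out from 34: MnO2 (CH2Cl2, 0 °C) should give the (Z)-enal F1, and immediate methylenation (Ph3P=CH2, THF, −78 °C) the (Z)-1,3-diene F2. 9-BBN adds to the terminal vinyl group of such dienes to give the homoallylic borane F3, and the palladium conditions of step 26 would close the ring to the macrocyclic triene F4. Epoxidation of the C12=C13 alkene of F4 (dimethyldioxirane, acetone/CH2Cl2, −78 °C) comes back to the route at 39. In that last operation the choice between the two trisubstituted alkenes and between the two faces rests on the ring conformation and would have to be established.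

Step 3 (rhodium conjugate addition). The 1-substituted alkenyl–rhodium species may insert too slowly into the lactone, so that protodeboronation or loss of the allylic oxygen takes over, or the face selection may be poorer than for aryl groups. The fallback builds C1 by desymmetrisation of a glutaric anhydride. It sets out from 2: magnesium insertion (THF) gives the Grignard reagent F5, and copper-catalysed 1,4-addition (CuBr·SMe2 10 mol%, TMSCl, THF, −40 °C) to purchased dimethyl glutaconate gives the diester F6. Saponification (LiOH) gives the diacid F7 and acetic anhydride (60 °C) the anhydride F8. Methanolysis catalysed by (DHQD)2AQN or its pseudo-enantiomer (DHQ)2AQN, whichever delivers it, gives the hemiester F9. LiBH4 (THF) reduces the ester of the carboxylate salt to the hydroxy acid F10, which lactonises with catalytic TsOH and comes back to the route at 5.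

Step 8 (doubly decarboxylative coupling). Homo-coupling of each radical and reduction to the alkanes may outrun the hetero-coupling, and the excess of 13 may not compensate if the two esters are reduced at very different rates. The fallback keeps the C2–C3 bond but makes one partner a preformed nucleophile. It sets out from 8: esterification with N-hydroxypyridine-2-thione (DCC) gives the Barton ester F11, and photolysis with CHI3 gives the primary iodide F12 (Barton decarboxylative iodination). Zinc insertion (Zn, LiCl, THF) gives the alkylzinc iodide F13, and nickel-catalysed decarboxylative alkyl–alkyl Negishi coupling with 13 (NiCl2(dme), 4,4'-di-tert-butyl-2,2'-bipyridine, THF/DMF, rt) comes back to the route at 14.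

**Further compounds**
F1 | step 26 | methyl 2-[(2Z,5S,8S,12E)-8-hydroxy-13-iodo-2,8,12-trimethyl-1,9-dioxotrideca-2,12-dien-5-yl]prop-2-enoate | O=C/C(C)=C\C[C@@H](C(=C)C(=O)OC)CC[C@](C)(O)C(=O)CC/C(C)=C/I
F2 | step 26 | methyl 2-[(3Z,6S,9S,13E)-9-hydroxy-14-iodo-3,9,13-trimethyl-10-oxotetradeca-1,3,13-trien-6-yl]prop-2-enoate | C=C/C(C)=C\C[C@@H](C(=C)C(=O)OC)CC[C@](C)(O)C(=O)CC/C(C)=C/I
F3 | step 26 | methyl 2-[(3Z,6S,9S,13E)-1-(9-BBN-9-yl)-9-hydroxy-14-iodo-3,9,13-trimethyl-10-oxotetradeca-3,13-dien-6-yl]prop-2-enoate | B1(CC/C(C)=C\C[C@@H](C(=C)C(=O)OC)CC[C@](C)(O)C(=O)CC/C(C)=C/I)C2CCCC1CCC2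
F4 | step 26 | methyl 2-[(1S,4S,8E,12Z)-4-hydroxy-4,8,12-trimethyl-5-oxocyclotetradeca-8,12-dien-1-yl]prop-2-enoate | C=C(C(=O)OC)[C@H]1CC[C@](C)(O)C(=O)CC/C(C)=C/CC/C(C)=C\C1
F5 | step 3 | [3-(PMB-oxy)prop-1-en-2-yl]magnesium bromide | C=C(COCc1ccc(OC)cc1)[Mg]Br
F6 | step 3 | dimethyl 3-[3-(PMB-oxy)prop-1-en-2-yl]pentanedioate | COC(=O)CC(CC(=O)OC)C(=C)COCc1ccc(OC)cc1
F7 | step 3 | 3-[3-(PMB-oxy)prop-1-en-2-yl]pentanedioic acid | OC(=O)CC(CC(=O)O)C(=C)COCc1ccc(OC)cc1
F8 | step 3 | 4-[3-(PMB-oxy)prop-1-en-2-yl]oxane-2,6-dione | O=C1CC(CC(=O)O1)C(=C)COCc1ccc(OC)cc1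
F9 | step 3 | (S)-5-methoxy-5-oxo-3-[3-(PMB-oxy)prop-1-en-2-yl]pentanoic acid | OC(=O)C[C@H](C(=C)COCc1ccc(OC)cc1)CC(=O)OC
F10 | step 3 | (R)-5-hydroxy-3-[3-(PMB-oxy)prop-1-en-2-yl]pentanoic acid | OC(=O)C[C@H](C(=C)COCc1ccc(OC)cc1)CCO
F11 | step 8 | 2-thioxopyridin-1(2H)-yl (R)-5-(TBS-oxy)-3-[3-(PMB-oxy)prop-1-en-2-yl]pentanoate | S=c1ccccn1OC(=O)C[C@H](C(=C)COCc1ccc(OC)cc1)CCO[Si](C)(C)C(C)(C)C
F12 | step 8 | tert-butyl{[(3S)-3-(iodomethyl)-4-(PMB-oxymethyl)pent-4-en-1-yl]oxy}dimethylsilane | IC[C@H](C(=C)COCc1ccc(OC)cc1)CCO[Si](C)(C)C(C)(C)C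
F13 | step 8 | {(2S)-4-(TBS-oxy)-2-[3-(PMB-oxy)prop-1-en-2-yl]butyl}zinc iodide | I[Zn]C[C@H](C(=C)COCc1ccc(OC)cc1)CCO[Si](C)(C)C(C)(C)C
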